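**Plan**

- Retrosynthesis: the C4' carbinol goes back to the lower ketone. Upper ring C is cut at C4–C4a (Friedel–Crafts), then at C2–O1 (phenol plus epoxide) and at C3–C4 (alkyne plus aldehyde on C6'). Lower ring C is cut at C2'–O1' and at the chalcone C=C (epoxide, aldol).
- Enabling feature: in upper ring C (O1, C2, C3, C4, C4a, C8a) C4 is benzylic to lower ring A at C6' (para to O1', ortho to the C7' oxygen). C4a is the only free carbon ortho to the O1 aryl ether (C8 is oxygenated) and lies para to the C7 oxygen.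
- Forward: lower ring C closes first (chalcone, epoxide, dihydroflavonol). The C4–C3–C2 chain is joined at C6' by alkynylation, the O1 aryl ether is attached at C2, and upper ring C closes last. Deprotection and ketone reduction follow.
- Stereochemistry: C2'/C3' come from a Juliá–Colonna epoxidation. Upper C3 and C2 come from a relay carbinol at C4 (BINOL–Ti alkynylation) through threo-selective epoxidation and SN2 opening. C4 is set in the ring closure (trans to O3 by ester bridging), and C4' by NaBH4 (trans to O3').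

Key step: step 17

Remark: primed locants are those of the lower flavan unit; the SMILES is read as upper (2R,3R,4S) = 2,3-cis-3,4-trans and lower (2R,3S,4R) = 2,3-trans-3,4-trans, and the CIP descriptors at upper C4 (R with benzyl ethers, S in the free phenols) and at the chain carbon that becomes C3 (R in the diol, S in the dibenzoate) change with the substituents while the geometry stays the same.

**Route**

Step 1
Reactants: 1 gallacetophenone
Product: 2 1-[3,4-bis(benzyloxy)-2-hydroxyphenyl]ethan-1-one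
Conditions: BnBr (2.1 equiv), K2CO3, acetone, reflux
Reagents that add atoms: benzyl bromide, BrCc1ccccc1
Why: Williamson etherification alkylates the 4- and 3-hydroxyls, while the 2-hydroxyl, hydrogen-bonded to the acetyl carbonyl, should stay free for the later chalcone chemistry.

Step 2
Reactants: 2 1-[3,4-bis(benzyloxy)-2-hydroxyphenyl]ethan-1-one
Product: 3 1-[3,4-bis(benzyloxy)-5-bromo-2-hydroxyphenyl]ethan-1-one
Conditions: NBS, MeCN, 0 °C to rt
Reagents that add atoms: N-bromosuccinimide, O=C1CCC(=O)N1Br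
Why: Electrophilic aromatic bromination should go para to the free phenol (C5, also ortho to the C4 benzyloxy group), the only activated open position, which installs the handle for the later C6' carbon.

Step 3
Reactants: 3 1-[3,4-bis(benzyloxy)-5-bromo-2-hydroxyphenyl]ethan-1-one
Product: 4 1-[3,4-bis(benzyloxy)-5-bromo-2-(methoxymethoxy)phenyl]ethan-1-one
Conditions: NaH, MOMCl, DMF, 0 °C
Reagents that add atoms: chloromethyl methyl ether, COCCl
Why: Williamson etherification of the sodium phenoxide gives the MOM ether, which keeps the phenol from cyclising during the chalcone epoxidation and is removed later by acid.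

Step 4
Reactants: 4 1-[3,4-bis(benzyloxy)-5-bromo-2-(methoxymethoxy)phenyl]ethan-1-one; 5 4-(benzyloxy)benzaldehyde
Product: 6 (E)-1-[3,4-bis(benzyloxy)-5-bromo-2-(methoxymethoxy)phenyl]-3-[4-(benzyloxy)phenyl]prop-2-en-1-one
Conditions: KOH, EtOH/THF, rt
Reagents that add atoms: none
Why: Claisen–Schmidt aldol condensation of the methyl ketone enolate with the non-enolisable aldehyde, followed by E1cB dehydration, should give the conjugated E-enone.

Step 5
Reactants: 6 (E)-1-[3,4-bis(benzyloxy)-5-bromo-2-(methoxymethoxy)phenyl]-3-[4-(benzyloxy)phenyl]prop-2-en-1-one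
Product: 7 [3,4-bis(benzyloxy)-5-bromo-2-(methoxymethoxy)phenyl][(2R,3S)-3-[4-(benzyloxy)phenyl]oxiran-2-yl]methanone
Conditions: poly-L-leucine, 30% H2O2, NaOH, toluene/H2O, rt
Reagents that add atoms: hydrogen peroxide, OO
Why: Juliá–Colonna epoxidation (Weitz–Scheffer addition of hydroperoxide inside the helical poly-L-leucine) should deliver oxygen to one enone face and give the (αR,βS) trans-epoxide, which sets the future C3' and, after inversion, C2'.

Step 6
Reactants: 7 [3,4-bis(benzyloxy)-5-bromo-2-(methoxymethoxy)phenyl][(2R,3S)-3-[4-(benzyloxy)phenyl]oxiran-2-yl]methanone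
Product: 9 (2R,3R)-7,8-bis(benzyloxy)-2-[4-(benzyloxy)phenyl]-6-bromo-3-hydroxychroman-4-one, via 2'-hydroxy epoxy ketone 8 (not isolated)
Conditions: HCl (cat.), MeOH/THF, 50 °C
Reagents that add atoms: none
Why: Acid removes the MOM group and the freed phenol opens the protonated epoxide at the benzylic carbon (6-endo intramolecular epoxide opening) with inversion, which should give the 2,3-trans dihydroflavonol, C3 keeping the configuration of step 5 and trans also being the thermodynamic outcome if the benzylic C–O bond ionises.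

Step 7
Reactants: 9 (2R,3R)-7,8-bis(benzyloxy)-2-[4-(benzyloxy)phenyl]-6-bromo-3-hydroxychroman-4-one
Product: 10 (2R,3R)-3,7,8-tris(benzyloxy)-2-[4-(benzyloxy)phenyl]-6-bromochroman-4-one
Conditions: BnOC(=NH)CCl3, TfOH (cat.), CH2Cl2/cyclohexane, 0 °C to rt
Reagents that add atoms: benzyl 2,2,2-trichloroacetimidate, ClC(Cl)(Cl)C(=N)OCc1ccccc1
Why: Acid-catalysed O-benzylation with the trichloroacetimidate avoids the base that would enolise or ring-open the dihydroflavonol, so C2 and C3 should be preserved.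

Step 8
Reactants: 10 (2R,3R)-3,7,8-tris(benzyloxy)-2-[4-(benzyloxy)phenyl]-6-bromochroman-4-one
Product: 11 (2R,3R)-3,7,8-tris(benzyloxy)-2-[4-(benzyloxy)phenyl]-6-vinylchroman-4-one
Conditions: CH2=CHSnBu3, Pd(PPh3)4 (cat.), toluene, 100 °C
Reagents that add atoms: tributyl(vinyl)stannane, C=C[Sn](CCCC)(CCCC)CCCC
Why: Stille coupling (oxidative addition of the aryl bromide to zerovalent palladium, transmetalation from tin, reductive elimination) runs under neutral conditions that should leave the base-labile chromanone intact.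

Step 9
Reactants: 11 (2R,3R)-3,7,8-tris(benzyloxy)-2-[4-(benzyloxy)phenyl]-6-vinylchroman-4-one
Product: 12 (2R,3R)-3,7,8-tris(benzyloxy)-2-[4-(benzyloxy)phenyl]-4-oxochromane-6-carbaldehyde
Conditions: OsO4 (cat.), NaIO4, 2,6-lutidine, dioxane/H2O, rt
Reagents that add atoms: sodium periodate, [Na+].[O-]I(=O)(=O)=O
Why: Lemieux–Johnson oxidation (osmylation of the styrene, periodate cleavage of the diol) should give the aryl aldehyde, with 2,6-lutidine suppressing over-oxidation and the benzyl ethers and chromanone being inert.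

Step 10
Reactants: 13 2,3-dihydroxybenzaldehyde
Product: 14 2,3-bis(benzyloxy)benzaldehyde
Conditions: BnBr, K2CO3, DMF, rt
Reagents that add atoms: benzyl bromide, BrCc1ccccc1
Why: Williamson etherification of both phenoxides protects the two oxygens that become O7 and O8 of the upper unit.

Step 11
Reactants: 14 2,3-bis(benzyloxy)benzaldehyde
Product: 16 2,3-bis(benzyloxy)phenol, via 2,3-bis(benzyloxy)phenyl formate 15 (not isolated)
Conditions: mCPBA, CH2Cl2, rt; then K2CO3 (cat.), MeOH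
Reagents that add atoms: 3-chloroperbenzoic acid, OOC(=O)c1cccc(Cl)c1
Why: Baeyer–Villiger (Dakin-type) oxidation, in which the electron-rich aryl group migrates in the Criegee intermediate, gives the aryl formate, which mild methanolysis should convert to the phenol.

Step 12
Reactants: 12 (2R,3R)-3,7,8-tris(benzyloxy)-2-[4-(benzyloxy)phenyl]-4-oxochromane-6-carbaldehyde; 17 1-(benzyloxy)-4-ethynylbenzene
Product: 18 (2R,3R)-3,7,8-tris(benzyloxy)-2-[4-(benzyloxy)phenyl]-6-[(1R)-3-[4-(benzyloxy)phenyl]-1-hydroxyprop-2-yn-1-yl]chroman-4-one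
Conditions: Et2Zn (2 equiv), toluene, reflux (alkyne only); then (R)-BINOL (0.4 equiv), Ti(OiPr)4 (1 equiv), CH2Cl2, rt
Reagents that add atoms: none
Why: BINOL–Ti(OiPr)4-catalysed asymmetric addition of the alkynylzinc reagent to the aryl aldehyde spares the chromanone ketone, and (R)-BINOL should direct the alkynyl group to the Re face to give the (R)-carbinol, a relay stereocenter that is erased again in step 17.

Step 13
Reactants: 18 (2R,3R)-3,7,8-tris(benzyloxy)-2-[4-(benzyloxy)phenyl]-6-[(1R)-3-[4-(benzyloxy)phenyl]-1-hydroxyprop-2-yn-1-yl]chroman-4-one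
Product: 19 (2R,3R)-3,7,8-tris(benzyloxy)-2-[4-(benzyloxy)phenyl]-6-[(1R,2Z)-3-[4-(benzyloxy)phenyl]-1-hydroxyprop-2-en-1-yl]chroman-4-one
Conditions: H2 (1 atm), Pd/CaCO3 (Pb(OAc)2-poisoned), quinoline, EtOAc, rt
Reagents that add atoms: none
Why: Semi-hydrogenation on the poisoned palladium surface (Lindlar conditions) adds H2 syn and should stop at the Z-alkene without touching the benzyl ethers, the ketone or the carbinol.

Step 14
Reactants: 19 (2R,3R)-3,7,8-tris(benzyloxy)-2-[4-(benzyloxy)phenyl]-6-[(1R,2Z)-3-[4-(benzyloxy)phenyl]-1-hydroxyprop-2-en-1-yl]chroman-4-one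
Product: 20 (2R,3R)-3,7,8-tris(benzyloxy)-2-[4-(benzyloxy)phenyl]-6-[(S)-{(2R,3S)-3-[4-(benzyloxy)phenyl]oxiran-2-yl}(hydroxy)methyl]chroman-4-one
Conditions: mCPBA, NaHCO3, CH2Cl2, 0 °C
Reagents that add atoms: 3-chloroperbenzoic acid, OOC(=O)c1cccc(Cl)c1
Why: In this hydroxyl-directed peracid epoxidation (Henbest), 1,3-allylic strain holds the carbinol hydrogen in the alkene plane of the Z-allylic alcohol, so the hydrogen-bonded peracid should add syn to OH and give the threo cis-epoxy alcohol, which fixes C3 and, after inversion in step 15, C2.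

Step 15
Reactants: 20 (2R,3R)-3,7,8-tris(benzyloxy)-2-[4-(benzyloxy)phenyl]-6-[(S)-{(2R,3S)-3-[4-(benzyloxy)phenyl]oxiran-2-yl}(hydroxy)methyl]chroman-4-one; 16 2,3-bis(benzyloxy)phenol
Product: 21 (2R,3R)-3,7,8-tris(benzyloxy)-6-[(1S,2R,3R)-3-[2,3-bis(benzyloxy)phenoxy]-3-[4-(benzyloxy)phenyl]-1,2-dihydroxypropyl]-2-[4-(benzyloxy)phenyl]chroman-4-one
Conditions: 16 (4 equiv), Ti(OiPr)4 (1.5 equiv), toluene, 0 °C to rt
Reagents that add atoms: none
Why: In this Ti(OiPr)4-mediated opening of a 2,3-epoxy alcohol the titanium alkoxide chelate activates the epoxide and the phenol should attack the distal benzylic carbon (C2) in an SN2 process with inversion, giving the threo 2-aryloxy 3-ol that maps onto the 2,3-cis flavan.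

Step 16
Reactants: 21 (2R,3R)-3,7,8-tris(benzyloxy)-6-[(1S,2R,3R)-3-[2,3-bis(benzyloxy)phenoxy]-3-[4-(benzyloxy)phenyl]-1,2-dihydroxypropyl]-2-[4-(benzyloxy)phenyl]chroman-4-one
Product: 22 (1S,2S,3R)-3-[2,3-bis(benzyloxy)phenoxy]-3-[4-(benzyloxy)phenyl]-1-[(2R,3R)-3,7,8-tris(benzyloxy)-2-[4-(benzyloxy)phenyl]-4-oxochroman-6-yl]propane-1,2-diyl dibenzoate
Conditions: BzCl, pyridine, DMAP (cat.), CH2Cl2, 0 °C to rt
Reagents that add atoms: benzoyl chloride, O=C(Cl)c1ccccc1
Why: DMAP-catalysed nucleophilic acyl substitution should esterify both secondary hydroxyls, providing the leaving group at C4 and the participating group at C3 in one operation.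

Step 17
Reactants: 22 (1S,2S,3R)-3-[2,3-bis(benzyloxy)phenoxy]-3-[4-(benzyloxy)phenyl]-1-[(2R,3R)-3,7,8-tris(benzyloxy)-2-[4-(benzyloxy)phenyl]-4-oxochroman-6-yl]propane-1,2-diyl dibenzoate
Product: 24 (2R,3R,4R)-7,8-bis(benzyloxy)-2-[4-(benzyloxy)phenyl]-4-[(2R,3R)-3,7,8-tris(benzyloxy)-2-[4-(benzyloxy)phenyl]-4-oxochroman-6-yl]chroman-3-yl benzoate, via trans-dioxolanylium triflate 23 (not isolated)
Conditions: Me3SiOTf (0.5 equiv), 4 Å MS, CH2Cl2 (0.01 M), −40 to 0 °C
Reagents that add atoms: none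
Why: Me3SiOTf silylates the C4 benzoate carbonyl and the C4–O bond ionises to a benzylic cation stabilised by lower ring A (O1' para and the C7' oxygen ortho to C6'); the C3 benzoate carbonyl captures it reversibly as a 2-phenyl-1,3-dioxolan-2-ylium ion, and because the (1S) epimer would first give the cis ion, which reopens through the cation, the more stable trans-4,5-disubstituted ion 23 should be reached whichever C4 epimer is used. The tethered 2,3-bis(benzyloxy)phenoxy ring then attacks C4 through C4a and loses a proton to form C4–C4a; the closest known reactions are the acid-promoted Friedel–Crafts cyclisation of 3-aryloxy-1-arylpropyl cations and of aryl glycidyl ethers to 4-arylchromans and the 1,2-trans substitution of vicinal diol esters under neighbouring-group participation. Ring C closes in a six-membered exo-tet mode at C4 (exo-trig if the free cation reacts), endo with respect to the arene C4a–C8a bond. The new stereocenter C4 is set by anti attack on the trans-dioxolanylium ion, which places the lower aryl group trans to O3, and the free cation should give the same result because 1,3-allylic strain keeps H3 in the cation plane and the tether through C2 brings C4a in anti to O3. The step needs ionisation at C4 and not at the C2–O1 benzylic ether, which the far better leaving-group ability of the silylated benzoate secures, and attack through C4a only, which is secured because C8 is substituted and C4a (ortho to O1, para to the C7 benzyloxy group) is the one carbon that can reach C4 in a six-membered ring. C2 and C3 are not touched, and high dilution at low temperature should suppress intermolecular arylation and benzyl ether cleavage.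

Step 18
Reactants: 24 (2R,3R,4R)-7,8-bis(benzyloxy)-2-[4-(benzyloxy)phenyl]-4-[(2R,3R)-3,7,8-tris(benzyloxy)-2-[4-(benzyloxy)phenyl]-4-oxochroman-6-yl]chroman-3-yl benzoate
Product: 25 (2R,3R)-3,7,8-tris(benzyloxy)-2-[4-(benzyloxy)phenyl]-6-[(2R,3R,4R)-7,8-bis(benzyloxy)-2-[4-(benzyloxy)phenyl]-3-hydroxychroman-4-yl]chroman-4-one
Conditions: K2CO3 (0.3 equiv), MeOH/THF, 0 °C to rt
Reagents that add atoms: none
Why: Base-catalysed transesterification (methanolysis) should remove the secondary benzoate as methyl benzoate, substoichiometric carbonate at low temperature being chosen to limit enolisation of the 3-O-benzyl chromanone.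

Step 19
Reactants: 25 (2R,3R)-3,7,8-tris(benzyloxy)-2-[4-(benzyloxy)phenyl]-6-[(2R,3R,4R)-7,8-bis(benzyloxy)-2-[4-(benzyloxy)phenyl]-3-hydroxychroman-4-yl]chroman-4-one
Product: 26 (2R,3R)-3,7,8-trihydroxy-2-(4-hydroxyphenyl)-6-[(2R,3R,4S)-3,7,8-trihydroxy-2-(4-hydroxyphenyl)chroman-4-yl]chroman-4-one
Conditions: H2 (1 atm), Pd(OH)2/C, THF/MeOH, rt
Reagents that add atoms: none
Why: Hydrogenolysis over Pd(OH)2/C should cleave all seven benzyl ethers under neutral conditions while the aryl ketone, the C4–aryl bond and the ring C–O bonds stay intact.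

Step 20
Reactants: 26 (2R,3R)-3,7,8-trihydroxy-2-(4-hydroxyphenyl)-6-[(2R,3R,4S)-3,7,8-trihydroxy-2-(4-hydroxyphenyl)chroman-4-yl]chroman-4-one
Product: 27 (2R,3S,4R)-2-(4-hydroxyphenyl)-6-[(2R,3R,4S)-3,7,8-trihydroxy-2-(4-hydroxyphenyl)chroman-4-yl]chromane-3,4,7,8-tetrol
Conditions: NaBH4, MeOH, 0 °C; neutral work-up under argon
Reagents that add atoms: none
Why: In this borohydride reduction of a free-phenolic dihydroflavonol, axial hydride delivery to the C4' carbonyl should give the equatorial 4'-hydroxyl trans to the equatorial 3'-hydroxyl, as in the known conversion of 2,3-trans dihydroflavonols into 2,3-trans-3,4-trans flavan-3,4-diols.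

**Compound list**

1 | gallacetophenone, 1-(2,3,4-trihydroxyphenyl)ethan-1-one | CC(=O)c1ccc(O)c(O)c1O | starting material
2 | 1-[3,4-bis(benzyloxy)-2-hydroxyphenyl]ethan-1-one | CC(=O)c1ccc(OCc2ccccc2)c(OCc2ccccc2)c1O | intermediate
3 | 1-[3,4-bis(benzyloxy)-5-bromo-2-hydroxyphenyl]ethan-1-one | CC(=O)c1cc(Br)c(OCc2ccccc2)c(OCc2ccccc2)c1O | intermediate
4 | 1-[3,4-bis(benzyloxy)-5-bromo-2-(methoxymethoxy)phenyl]ethan-1-one | CC(=O)c1cc(Br)c(OCc2ccccc2)c(OCc2ccccc2)c1OCOC | intermediate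
5 | 4-(benzyloxy)benzaldehyde | O=Cc1ccc(OCc2ccccc2)cc1 | starting material
6 | (E)-1-[3,4-bis(benzyloxy)-5-bromo-2-(methoxymethoxy)phenyl]-3-[4-(benzyloxy)phenyl]prop-2-en-1-one | O=C(/C=C/c1ccc(OCc2ccccc2)cc1)c1cc(Br)c(OCc2ccccc2)c(OCc2ccccc2)c1OCOC | intermediate
7 | [3,4-bis(benzyloxy)-5-bromo-2-(methoxymethoxy)phenyl][(2R,3S)-3-[4-(benzyloxy)phenyl]oxiran-2-yl]methanone | O=C(c1cc(Br)c(OCc2ccccc2)c(OCc2ccccc2)c1OCOC)[C@@H]1O[C@H]1c1ccc(OCc2ccccc2)cc1 | intermediate
8 | 2'-hydroxy epoxy ketone, [3,4-bis(benzyloxy)-5-bromo-2-hydroxyphenyl][(2R,3S)-3-[4-(benzyloxy)phenyl]oxiran-2-yl]methanone (not isolated) | O=C(c1cc(Br)c(OCc2ccccc2)c(OCc2ccccc2)c1O)[C@@H]1O[C@H]1c1ccc(OCc2ccccc2)cc1 | intermediate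
9 | (2R,3R)-7,8-bis(benzyloxy)-2-[4-(benzyloxy)phenyl]-6-bromo-3-hydroxychroman-4-one (2,3-trans) | O=C1c2cc(Br)c(OCc3ccccc3)c(OCc3ccccc3)c2O[C@H](c2ccc(OCc3ccccc3)cc2)[C@H]1O | intermediate
10 | (2R,3R)-3,7,8-tris(benzyloxy)-2-[4-(benzyloxy)phenyl]-6-bromochroman-4-one | O=C1c2cc(Br)c(OCc3ccccc3)c(OCc3ccccc3)c2O[C@H](c2ccc(OCc3ccccc3)cc2)[C@H]1OCc1ccccc1 | intermediate
11 | (2R,3R)-3,7,8-tris(benzyloxy)-2-[4-(benzyloxy)phenyl]-6-vinylchroman-4-one | O=C1c2cc(C=C)c(OCc3ccccc3)c(OCc3ccccc3)c2O[C@H](c2ccc(OCc3ccccc3)cc2)[C@H]1OCc1ccccc1 | intermediate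
12 | (2R,3R)-3,7,8-tris(benzyloxy)-2-[4-(benzyloxy)phenyl]-4-oxochromane-6-carbaldehyde | O=C1c2cc(C=O)c(OCc3ccccc3)c(OCc3ccccc3)c2O[C@H](c2ccc(OCc3ccccc3)cc2)[C@H]1OCc1ccccc1 | intermediate
13 | 2,3-dihydroxybenzaldehyde | O=Cc1cccc(O)c1O | starting material
14 | 2,3-bis(benzyloxy)benzaldehyde | O=Cc1cccc(OCc2ccccc2)c1OCc1ccccc1 | intermediate
15 | 2,3-bis(benzyloxy)phenyl formate (not isolated) | O=COc1cccc(OCc2ccccc2)c1OCc1ccccc1 | intermediate
16 | 2,3-bis(benzyloxy)phenol | Oc1cccc(OCc2ccccc2)c1OCc1ccccc1 | intermediate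
17 | 1-(benzyloxy)-4-ethynylbenzene | C#Cc1ccc(OCc2ccccc2)cc1 | starting material
18 | (2R,3R)-3,7,8-tris(benzyloxy)-2-[4-(benzyloxy)phenyl]-6-[(1R)-3-[4-(benzyloxy)phenyl]-1-hydroxyprop-2-yn-1-yl]chroman-4-one | O=C1c2cc([C@H](O)C#Cc3ccc(OCc4ccccc4)cc3)c(OCc3ccccc3)c(OCc3ccccc3)c2O[C@H](c2ccc(OCc3ccccc3)cc2)[C@H]1OCc1ccccc1 | intermediate
19 | (2R,3R)-3,7,8-tris(benzyloxy)-2-[4-(benzyloxy)phenyl]-6-[(1R,2Z)-3-[4-(benzyloxy)phenyl]-1-hydroxyprop-2-en-1-yl]chroman-4-one | O=C1c2cc([C@H](O)/C=C\c3ccc(OCc4ccccc4)cc3)c(OCc3ccccc3)c(OCc3ccccc3)c2O[C@H](c2ccc(OCc3ccccc3)cc2)[C@H]1OCc1ccccc1 | intermediate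
20 | (2R,3R)-3,7,8-tris(benzyloxy)-2-[4-(benzyloxy)phenyl]-6-[(S)-{(2R,3S)-3-[4-(benzyloxy)phenyl]oxiran-2-yl}(hydroxy)methyl]chroman-4-one (threo, cis-epoxide) | O=C1c2cc([C@H](O)[C@H]3O[C@H]3c3ccc(OCc4ccccc4)cc3)c(OCc3ccccc3)c(OCc3ccccc3)c2O[C@H](c2ccc(OCc3ccccc3)cc2)[C@H]1OCc1ccccc1 | intermediate
21 | (2R,3R)-3,7,8-tris(benzyloxy)-6-[(1S,2R,3R)-3-[2,3-bis(benzyloxy)phenoxy]-3-[4-(benzyloxy)phenyl]-1,2-dihydroxypropyl]-2-[4-(benzyloxy)phenyl]chroman-4-one | O=C1c2cc([C@H](O)[C@@H](O)[C@H](Oc3cccc(OCc4ccccc4)c3OCc3ccccc3)c3ccc(OCc4ccccc4)cc3)c(OCc3ccccc3)c(OCc3ccccc3)c2O[C@H](c2ccc(OCc3ccccc3)cc2)[C@H]1OCc1ccccc1 | intermediate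
22 | (1S,2S,3R)-3-[2,3-bis(benzyloxy)phenoxy]-3-[4-(benzyloxy)phenyl]-1-[(2R,3R)-3,7,8-tris(benzyloxy)-2-[4-(benzyloxy)phenyl]-4-oxochroman-6-yl]propane-1,2-diyl dibenzoate (key-step precursor) | O=C1c2cc([C@H](OC(=O)c3ccccc3)[C@@H](OC(=O)c3ccccc3)[C@H](Oc3cccc(OCc4ccccc4)c3OCc3ccccc3)c3ccc(OCc4ccccc4)cc3)c(OCc3ccccc3)c(OCc3ccccc3)c2O[C@H](c2ccc(OCc3ccccc3)cc2)[C@H]1OCc1ccccc1 | intermediate
23 | trans-dioxolanylium triflate: 2-phenyl-1,3-dioxolan-2-ylium ion spanning O3 and O4 of the chain, lower aryl group on C4 trans to the aryloxy(aryl)methyl group on C3 (not isolated) | O=C1c2cc([C@@H]3[O+]=C(c4ccccc4)O[C@H]3[C@H](Oc3cccc(OCc4ccccc4)c3OCc3ccccc3)c3ccc(OCc4ccccc4)cc3)c(OCc3ccccc3)c(OCc3ccccc3)c2O[C@H](c2ccc(OCc3ccccc3)cc2)[C@H]1OCc1ccccc1.[O-]S(=O)(=O)C(F)(F)F | intermediate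
24 | (2R,3R,4R)-7,8-bis(benzyloxy)-2-[4-(benzyloxy)phenyl]-4-[(2R,3R)-3,7,8-tris(benzyloxy)-2-[4-(benzyloxy)phenyl]-4-oxochroman-6-yl]chroman-3-yl benzoate (upper unit 2,3-cis-3,4-trans; key-step product) | O=C1c2cc([C@H]3c4ccc(OCc5ccccc5)c(OCc5ccccc5)c4O[C@H](c4ccc(OCc5ccccc5)cc4)[C@@H]3OC(=O)c3ccccc3)c(OCc3ccccc3)c(OCc3ccccc3)c2O[C@H](c2ccc(OCc3ccccc3)cc2)[C@H]1OCc1ccccc1 | intermediate
25 | (2R,3R)-3,7,8-tris(benzyloxy)-2-[4-(benzyloxy)phenyl]-6-[(2R,3R,4R)-7,8-bis(benzyloxy)-2-[4-(benzyloxy)phenyl]-3-hydroxychroman-4-yl]chroman-4-one | O=C1c2cc([C@H]3c4ccc(OCc5ccccc5)c(OCc5ccccc5)c4O[C@H](c4ccc(OCc5ccccc5)cc4)[C@@H]3O)c(OCc3ccccc3)c(OCc3ccccc3)c2O[C@H](c2ccc(OCc3ccccc3)cc2)[C@H]1OCc1ccccc1 | intermediate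
26 | (2R,3R)-3,7,8-trihydroxy-2-(4-hydroxyphenyl)-6-[(2R,3R,4S)-3,7,8-trihydroxy-2-(4-hydroxyphenyl)chroman-4-yl]chroman-4-one | O=C1c2cc([C@H]3c4ccc(O)c(O)c4O[C@H](c4ccc(O)cc4)[C@@H]3O)c(O)c(O)c2O[C@H](c2ccc(O)cc2)[C@H]1O | intermediate
27 | (2R,3S,4R)-2-(4-hydroxyphenyl)-6-[(2R,3R,4S)-3,7,8-trihydroxy-2-(4-hydroxyphenyl)chroman-4-yl]chromane-3,4,7,8-tetrol (CNP0391561.5) | Oc1ccc([C@H]2Oc3c(ccc(O)c3O)[C@H](c3cc4c(c(O)c3O)O[C@H](c3ccc(O)cc3)[C@@H](O)[C@@H]4O)[C@H]2O)cc1 | target

**Step count and risks**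

Total step count: 20. Longest linear sequence: 18 steps (steps 1–9, then 12–20); the phenol branch (steps 10 and 11) joins at step 15.

The three steps most likely to fail:

Step 17. The closure may take place on the kinetically formed cis-dioxolanylium ion before it has equilibrated, which would erode the 3,4-trans selectivity. The C2–O1 benzylic ether may ionise in competition with the C4 benzoate, or the cation may be intercepted intermolecularly. The fallback replaces the ester-bridged cation by an epoxy-arene cyclisation, a known route to trans-4-arylchroman-3-ols. Diol 21 is taken through the Kolb–Sharpless sequence (MeC(OMe)3, PPTS; AcBr; K2CO3, MeOH): the cyclic orthoacetate F1 is opened by bromide at the benzylic carbon to the bromo acetate F2, and methanolysis closes this to the trans-epoxide F3 with net retention at C4. Treatment of F3 with BF3·OEt2 in CH2Cl2 at −78 °C should let the aryl ether attack the benzylic epoxide carbon through C4a with inversion and give the 3-ol 25 directly, where the route is rejoined at step 19.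

Step 15. The titanium-bound epoxide may open through a benzylic cation at C2 with loss of configuration, may take up isopropoxide in place of the hindered phenol, or the phenol may react through carbon. The fallback makes the aryl ether by a Mitsunobu displacement. Z-allylic alcohol 19 is dihydroxylated syn to its hydroxyl group with OsO4·TMEDA (hydrogen-bond-directed) to the triol F4. The threo C3,C4-diol is tied up as its trans-acetonide F5 (2,2-dimethoxypropane, PPTS). Phenol 16 then displaces the free C2 hydroxyl with inversion (PPh3, DIAD, toluene) to give the aryl ether acetonide F6, and aqueous AcOH releases diol 21, where the route is rejoined at step 16.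

Step 18. Methoxide may enolise the 3-O-benzyl chromanone and open it by retro-oxa-Michael elimination, which would scramble C2' and C3' before the hindered benzoate is cleaved. The fallback changes the order of the last operations. Ketone 24 is reduced first (NaBH4, THF/MeOH, 0 °C) to the 3',4'-trans alcohol F7, which can no longer enolise. The benzoate is then removed (K2CO3, MeOH) to give the benzyl-protected diol F8. Hydrogenolysis over Pd(OH)2/C in neutral EtOAc/MeOH, stopped at the calculated uptake to spare the benzylic C4' hydroxyl, should give target 27 directly.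

Further compounds
F1 | step 17 | cyclic orthoacetate (2-methoxy-2-methyl-1,3-dioxolane, trans-4,5-disubstituted) of diol 21 | O=C1c2cc([C@@H]3OC(C)(OC)O[C@H]3[C@H](Oc3cccc(OCc4ccccc4)c3OCc3ccccc3)c3ccc(OCc4ccccc4)cc3)c(OCc3ccccc3)c(OCc3ccccc3)c2O[C@H](c2ccc(OCc3ccccc3)cc2)[C@H]1OCc1ccccc1
F2 | step 17 | bromo acetate from 21: bromide at the benzylic chain carbon (inverted), acetate on the adjacent carbon | O=C1c2cc([C@@H](Br)[C@@H](OC(C)=O)[C@H](Oc3cccc(OCc4ccccc4)c3OCc3ccccc3)c3ccc(OCc4ccccc4)cc3)c(OCc3ccccc3)c(OCc3ccccc3)c2O[C@H](c2ccc(OCc3ccccc3)cc2)[C@H]1OCc1ccccc1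
F3 | step 17 | trans-epoxide across the future C3 and C4 (lower aryl group trans to the aryloxy(aryl)methyl group) | O=C1c2cc([C@@H]3O[C@H]3[C@H](Oc3cccc(OCc4ccccc4)c3OCc3ccccc3)c3ccc(OCc4ccccc4)cc3)c(OCc3ccccc3)c(OCc3ccccc3)c2O[C@H](c2ccc(OCc3ccccc3)cc2)[C@H]1OCc1ccccc1
F4 | step 15 | triol from hydroxyl-directed syn-dihydroxylation of 19 | O=C1c2cc([C@H](O)[C@@H](O)[C@@H](O)c3ccc(OCc4ccccc4)cc3)c(OCc3ccccc3)c(OCc3ccccc3)c2O[C@H](c2ccc(OCc3ccccc3)cc2)[C@H]1OCc1ccccc1
F5 | step 15 | trans-acetonide of F4 across the future O3 and O4, with the benzylic hydroxyl at the future C2 free | O=C1c2cc([C@@H]3OC(C)(C)O[C@H]3[C@@H](O)c3ccc(OCc4ccccc4)cc3)c(OCc3ccccc3)c(OCc3ccccc3)c2O[C@H](c2ccc(OCc3ccccc3)cc2)[C@H]1OCc1ccccc1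
F6 | step 15 | aryl ether acetonide (acetonide of diol 21) | O=C1c2cc([C@@H]3OC(C)(C)O[C@H]3[C@H](Oc3cccc(OCc4ccccc4)c3OCc3ccccc3)c3ccc(OCc4ccccc4)cc3)c(OCc3ccccc3)c(OCc3ccccc3)c2O[C@H](c2ccc(OCc3ccccc3)cc2)[C@H]1OCc1ccccc1
F7 | step 18 | 3',4'-trans alcohol from reduction of 24, upper 3-O-benzoate retained | O[C@@H]1c2cc([C@H]3c4ccc(OCc5ccccc5)c(OCc5ccccc5)c4O[C@H](c4ccc(OCc5ccccc5)cc4)[C@@H]3OC(=O)c3ccccc3)c(OCc3ccccc3)c(OCc3ccccc3)c2O[C@H](c2ccc(OCc3ccccc3)cc2)[C@H]1OCc1ccccc1
F8 | step 18 | benzyl-protected diol: upper 3-hydroxyl and lower 4'-hydroxyl free, seven benzyl ethers | O[C@@H]1c2cc([C@H]3c4ccc(OCc5ccccc5)c(OCc5ccccc5)c4O[C@H](c4ccc(OCc5ccccc5)cc4)[C@@H]3O)c(OCc3ccccc3)c(OCc3ccccc3)c2O[C@H](c2ccc(OCc3ccccc3)cc2)[C@H]1OCc1ccccc1
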